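## Structural features

The target is an achiral chain of eight oxygenated benzene rings, lettered A to H from the 2,4,6-trihydroxyphenyl end and joined only by seven diaryl ether oxygens; no carbon–carbon bond links two rings and there is no stereocentre, so no stereocentres stand next to each other. Ring A carries hydroxyls on C2, C4 and C6 around its ether carbon C1, rings B, D, F and H carry four oxygens in a 1,2,3,5 arrangement, and rings C, E and G carry five (ether oxygens on C1 and C2, hydroxyls on C3, C4 and C5, hydrogen on C6). Ring B is bridged through the meta pair C1/C5, whereas rings D and F are bridged through the para pair C1/C4, with C4 lying between two hydroxylated carbons. All 21 hydroxyls are free, and the catechol and vicinal triol arrays are oxidised to quinones by air, fastest in base, so the free polyphenol should be released only in a final neutral operation. The real difficulty is the regiocontrolled formation of seven ethers between electron-rich rings, six of them at a carbon flanked on both sides by oxygen substituents. The key step exploits three positional facts: the C4 hydroxyl of ring A is para to its ether carbon C1, and in rings C, E and G the C4 hydroxyl is para to ether carbon C1 and the C3 hydroxyl is ortho to ether carbon C2. Carried as formyl groups, these seven oxygens first make C1 and C2 electrophilic towards phenoxides and are afterwards turned into hydroxyls by peracid-induced aryl migration.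

## Logic of the disconnections

36 to 35. The fourteen benzylic O–C bonds are cut. A single kind of protecting group is removed by neutral hydrogenolysis and leaves as a volatile hydrocarbon, so the air-sensitive polyphenol is released without acid, base or chromatography. The forward step only needs 35 to be free of catalyst poisons and the product to be kept from air.

35 to 33. Seven aryl C–O bonds are cut (C4 of ring A; C3 and C4 of rings C, E and G) and traced back to aryl–CHO bonds, with 34 as the transient ester stage. Each of these oxygens is ortho or para to an ether carbon, so an acceptor in its place turns electron-rich ether carbons into sites for addition–elimination. The gain is that the three pentaoxygenated rings become one repeating electrophile. The demand is aryl rather than hydride migration at seven aldehydes of one molecule, without damage to benzyl ethers or electron-rich rings.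

33 to 32 + 25; 31 to 30 + 22; 29 to 28 + 22. The C2–O bonds of rings G, E and C are cut. Each C2 carries fluorine ortho to the C3 formyl group, so the bond forms by fluoride displacement and the chain shortens by one ring per cut. The demand is that only the unhindered hydroxyl of 22 reacts, that the hydroxyl between its two benzyloxy groups stays free, and that the dialdehyde units survive warm carbonate.

32 to 31 + 6; 30 to 29 + 6; 28 to 27 + 6. The C1–O bonds of rings G, E and C are cut. C1 is para to the C4 formyl group and is the more electrophilic of the two fluorinated carbons of 6, so one building block serves three rings. The demand is attack at C1 and not at C2 of 6, by phenoxides that are hindered in two of the three cases.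

27 to 26 to 11 + 16. 27 is traced back to its allyl ether 26, and the C1–O bond of ring A in 26 is then cut. The two hydroxyls of ring B differ too little in acidity and hindrance to be told apart, so the inner one is masked as an allyl ether while the outer one displaces the fluoride para to the ring A formyl group. The demand is a displacement at a carbon flanked by two benzyloxy groups and activated by a single formyl group.

6 to 3 to 2 to 1. The two aryl–CHO bonds and the benzyl O–C bond are cut. The first formyl group enters ortho to the phenol; the second enters by directed lithiation next to the masked first one and ortho to fluorine. The demand is lithiation at that carbon and not at the one between the benzyloxy group and fluorine.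

11 to 8 to 7. The C–F bond is cut. The carbon between the two benzyloxy groups is the most acidic ring position, so it can be lithiated and fluorinated once the aldehyde is masked. The demand is clean electrophilic fluorination of a hindered aryllithium.

16 to 14 to 13 to 12. The outer aryl C–O bond is traced back to an aryl–CHO bond, by the same peracid chemistry as the key step, and the three ether O–C bonds are cut. The demand is that benzylation stops after the para and one meta hydroxyl.

22 to 20 to 17. Two aryl C–O bonds are cut: the outer hydroxyl comes from para-oxidation of a 2,6-disubstituted phenol, and the phenol oxygen from lithiation, borylation and oxidation between two benzyloxy groups. The demand is that the oxidation-prone hydroquinone is handled under inert gas.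

25 to 23. One aryl C–O bond is traced back to an aryl–CHO bond, which serves as a single-site rehearsal of the key step.

## Other disconnections considered

Alternative 1: The cut is the C1–C2 bond of ring C, so that this ring is grown from a squarate. In the forward key step, heating racemic cyclobutenone A1 should open the four-membered ring to a dienylketene, and six-electron electrocyclisation followed by tautomerisation would give trimer A2, with ring C free only at C2–OH, silylated at C5 and benzylated at C3 and C4. In its favour, all five oxygens of ring C are placed by construction, the one hydroxyl that must next be arylated is the only free one, and the step is thermal and needs no reagent. On regiocontrol within one pentaoxygenated ring it is the better of the two plans, because the chosen plan depends on site selectivity in fluoride displacement, and it carries no risk of hydride migration or over-oxidation. Against it, one pentaoxygenated ring is made per sequence while the target has three, and each round needs a metalated aryloxyvinyl reagent from an ever larger aryl ether, addition to the squarate, silylation and thermolysis. The next bond (C2–O to ring D) must then be made by arylating the hindered phenol of A2 with an unactivated, electron-rich ring, the kind of copper- or palladium-mediated coupling the chosen plan avoids, and the silyl ether needs its own removal. In comparison, the two plans are equal on the correctness of the ring C oxygen pattern, the alternative is mechanistically cleaner for one ring, and it is clearly longer for the octamer, where the chosen plan spends two displacements per pentaoxygenated ring and one global oxidation.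

Alternative 2: The cut is the C3–C4 bond of ring A. In the forward key step, base closes diketo diester A3 by attack of the C6 methylene on the C1 ester (intramolecular Claisen condensation), and enolisation gives A4, in which ring A is a methyl 2,4,6-trihydroxybenzoate bearing the ether at C3. In its favour, the cyclisation is biomimetic and well precedented for simple 3,5-dioxo diesters, and ring A arrives with its three hydroxyls free. It also avoids the slow displacement at the doubly flanked fluoride of 11, so for the A–B bond it is the better idea. Against it, it solves the simplest ring and leaves the heptamer B–H to other chemistry, and A3 requires O-alkylation of a hindered heptameric phenol with a highly acidic halogenated tricarbonyl partner. O-acylation to a pyranone competes with the C-acylation that forms the arene, and the ester of A4 must afterwards be hydrolysed and decarboxylated. In comparison, structurally it adds a carbon that has to be deleted; mechanistically the C- versus O-cyclisation issue replaces the aryl- versus hydride-migration issue; in step economy it adds about three late steps on the most valuable intermediate for one ring, against one displacement in the chosen plan.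

Alternative 3: The cut removes three bonds of ring E (C5–C6, C1–C2 and C4–C5) and divides the molecule in the middle. In the forward key step, a Danheiser-type benzannulation, heating racemic cyclobutenone A5 (carrying rings F to H) gives a vinylketene that adds to ynol ether A6 (tetramer A–D) in a [2+2] cycloaddition; ring opening and six-electron closure then give octamer A7 with a free C5–OH on ring E. In its favour, it is the most convergent of the four plans (four rings plus three rings plus a four-carbon unit), and on convergence it is better than the linear chosen route. Both hindered ethers of ring E are carried in by the partners, so no C–O coupling is needed there, and the regiochemistry follows from the polarisation of the ynol ether. A7 needs only hydrogenolysis to reach the target, which equals the chosen end game and spares the peracid step. Against it, only ring E is made, so rings C and G inside A6 and A5 still need their own solution; A6 requires converting a doubly flanked phenol of a tetramer into an ethynyl ether under strongly basic conditions, A5 is a reduced squarate derivative of a trimer, and the ketene intermediates can dimerise or be trapped. In comparison, it is better on convergence and on the last steps, weaker on what it leaves unsolved, and, counting the fragment syntheses, its total is expected to exceed that of the chosen plan.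

Key step: step 20

Remark: a bromine in place of the fluorine of 11 would not be displaced by a phenoxide without copper, because one para formyl group does not activate a bromide flanked by two benzyloxy groups; the fluoride is therefore used.
Remark: the ring-by-ring connectivity of 33 and 35 was compared with 36 and agrees position by position.
Assumption: 7, 12, 17 and 23 are treated as catalogue chemicals.
Ring numbering used below: in rings C, E and G, C1 bears the ether to the preceding ring and C2 the ether to the following ring.

## Route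

Step 1
Reactants: 1 3,4-difluorophenol
Product: 2 4,5-difluoro-2-hydroxybenzaldehyde
Conditions: MgCl2, Et3N, (CH2O)n, MeCN, reflux; aq. HCl
Reagents that add atoms: paraformaldehyde (as formaldehyde), C=O
Why: Casnati–Skattebøl ortho-formylation: the magnesium phenoxide delivers formaldehyde to an ortho carbon and a second formaldehyde oxidises the benzylic alkoxide; the ortho position para to the C3 fluorine is open while the other lies between OH and F, so 2 should be the main isomer.

Step 2
Reactants: 2 4,5-difluoro-2-hydroxybenzaldehyde
Product: 3 2-(benzyloxy)-4,5-difluorobenzaldehyde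
Conditions: BnBr, K2CO3, DMF, rt
Reagents that add atoms: benzyl bromide, BrCc1ccccc1
Why: Williamson etherification of the acidic salicylaldehyde hydroxyl; at room temperature the weakly nucleophilic phenoxide should not displace the para-activated fluoride of a second molecule.

Step 3
Reactants: 3 2-(benzyloxy)-4,5-difluorobenzaldehyde
Product: 6 6-(benzyloxy)-3,4-difluorophthalaldehyde, via lithium α-amino alkoxide 4 (not isolated), via ortho-lithiated α-amino alkoxide 5 (not isolated)
Conditions: MeN(Li)CH2CH2NMe2 (from MeNHCH2CH2NMe2, n-BuLi), THF, −78 °C; n-BuLi, −78 °C; DMF, −78 to −40 °C; inverse quench into cold 1 M HCl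
Reagents that add atoms: N,N-dimethylformamide, CN(C)C=O
Why: Directed ortho-metalation with in situ α-amino alkoxide protection: the amide adds to the aldehyde and the chelating adduct 4 steers the base to the only carbon ortho to it, which is also ortho to fluorine, in preference to the carbon between OBn and F; DMF formylates 5 and acid releases both aldehydes. The temperature is kept at −78 °C so that the ortho-fluoro aryllithium does not lose LiF, and the acidic inverse quench protonates the liberated amines before they can attack the activated fluoride.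

Step 4
Reactants: 7 3,5-bis(benzyloxy)benzaldehyde
Product: 8 2-[3,5-bis(benzyloxy)phenyl]-1,3-dioxolane
Conditions: HOCH2CH2OH, TsOH (cat.), toluene, reflux, Dean–Stark
Reagents that add atoms: ethylene glycol, OCCO
Why: Acid-catalysed acetalisation with azeotropic removal of water masks the aldehyde against the organolithium of the next step.

Step 5
Reactants: 8 2-[3,5-bis(benzyloxy)phenyl]-1,3-dioxolane
Product: 11 3,5-bis(benzyloxy)-4-fluorobenzaldehyde, via 4-lithio dioxolane 9 (not isolated), via 4-fluoro dioxolane 10 (not isolated)
Conditions: n-BuLi, THF, 0 °C; (PhSO2)2NF, −78 °C to rt; 2 M HCl, THF, rt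
Reagents that add atoms: N-fluorobenzenesulfonimide, O=S(=O)(c1ccccc1)N(F)S(=O)(=O)c1ccccc1; water, O
Why: Directed ortho-metalation at the carbon between the two benzyloxy groups, the most acidic position of a resorcinol diether, followed by electrophilic fluorination of the aryllithium with the N–F reagent; aqueous acid removes the dioxolane in the work-up.

Step 6
Reactants: 12 3,4,5-trihydroxybenzaldehyde
Product: 13 3,4-bis(benzyloxy)-5-hydroxybenzaldehyde
Conditions: BnBr (2.0 equiv), K2CO3 (2.0 equiv), DMF, 0 °C to rt
Reagents that add atoms: benzyl bromide, BrCc1ccccc1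
Why: Williamson etherification with limiting base and halide: the hydroxyl para to the formyl group is the most acidic and reacts first, the second benzyl enters at one of the two equivalent meta hydroxyls, and 13 should be separable from mono- and tribenzyl ethers by its single free hydroxyl.

Step 7
Reactants: 13 3,4-bis(benzyloxy)-5-hydroxybenzaldehyde
Product: 14 3-(allyloxy)-4,5-bis(benzyloxy)benzaldehyde
Conditions: allyl bromide, K2CO3, DMF, rt
Reagents that add atoms: allyl bromide, C=CCBr
Why: Williamson etherification of the remaining phenol; the allyl group is orthogonal to benzyl ethers and aldehydes and is removed later under neutral conditions.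

Step 8
Reactants: 14 3-(allyloxy)-4,5-bis(benzyloxy)benzaldehyde
Product: 16 3-(allyloxy)-4,5-bis(benzyloxy)phenol, via aryl formate 15 (not isolated)
Conditions: mCPBA, CH2Cl2, 0 °C to rt; aq. Na2S2O3/NaHCO3 wash; Et3N, MeOH, rt
Reagents that add atoms: 3-chloroperbenzoic acid, OOC(=O)c1cccc(Cl)c1
Why: Baeyer–Villiger (Dakin-type) oxidation: the para benzyloxy group favours aryl migration in the Criegee adduct, the isolated allyl double bond reacts far more slowly with the peracid than the aldehyde, and amine-catalysed methanolysis frees the phenol. The conditions rehearse the key step.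

Step 9
Reactants: 17 1,3-bis(benzyloxy)benzene
Product: 20 2,6-bis(benzyloxy)phenol, via 2-lithio diether 18 (not isolated), via dimethyl arylboronate 19 (not isolated)
Conditions: n-BuLi, THF, 0 °C to rt; B(OMe)3, −78 °C to rt; 30% H2O2, AcOH, 0 °C
Reagents that add atoms: hydrogen peroxide, OO
Why: Directed ortho-metalation between the two benzyloxy groups, borylation of the aryllithium and oxidative C–B to C–O migration with peroxide, a standard one-pot phenol synthesis.

Step 10
Reactants: 20 2,6-bis(benzyloxy)phenol
Product: 22 2,6-bis(benzyloxy)benzene-1,4-diol, via 2,6-bis(benzyloxy)-1,4-benzoquinone 21 (not isolated)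
Conditions: ON(SO3K)2, KH2PO4, acetone/H2O, rt; then Na2S2O4, EtOAc/H2O, Ar
Reagents that add atoms: potassium nitrosodisulfonate ON(SO3K)2, [K+].[K+].[O]N(S(=O)(=O)[O-])S(=O)(=O)[O-]
Why: Teuber oxidation of a 2,6-disubstituted phenol with a free para position gives the para-quinone, which dithionite reduces to the hydroquinone in the same work-up; the product is kept under argon.

Step 11
Reactants: 23 3,4,5-tris(benzyloxy)benzaldehyde
Product: 25 3,4,5-tris(benzyloxy)phenol, via aryl formate 24 (not isolated)
Conditions: mCPBA, CH2Cl2, 0 °C to rt; aq. Na2S2O3/NaHCO3 wash; Et3N, MeOH, rt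
Reagents that add atoms: 3-chloroperbenzoic acid, OOC(=O)c1cccc(Cl)c1
Why: Baeyer–Villiger oxidation of a 3,4,5-trialkoxybenzaldehyde with aryl migration, then methanolysis of the formate; a second single-site model of the key step.

Step 12
Reactants: 11 3,5-bis(benzyloxy)-4-fluorobenzaldehyde; 16 3-(allyloxy)-4,5-bis(benzyloxy)phenol
Product: 26 4-[3-(allyloxy)-4,5-bis(benzyloxy)phenoxy]-3,5-bis(benzyloxy)benzaldehyde (dimer A–B allyl ether)
Conditions: Cs2CO3, DMSO, 4 Å MS, 110 °C, Ar
Reagents that add atoms: none
Why: Nucleophilic aromatic substitution: the para formyl group stabilises the Meisenheimer adduct and fluoride is the best leaving group for this mechanism; the unhindered phenoxide of 16 offsets the crowding by the two ortho benzyloxy groups, and the allyl ether ensures that only the outer oxygen of ring B can react.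

Step 13
Reactants: 26 dimer A–B allyl ether
Product: 27 3,5-bis(benzyloxy)-4-[3,4-bis(benzyloxy)-5-hydroxyphenoxy]benzaldehyde (dimer A–B phenol)
Conditions: Pd(PPh3)4 (cat.), morpholine, THF, rt
Reagents that add atoms: none
Why: Tsuji–Trost deallylation: zerovalent palladium ionises the aryl allyl ether to a π-allyl complex that morpholine captures; benzyl ethers, the diaryl ether and the aldehyde are untouched.

Step 14
Reactants: 27 dimer A–B phenol; 6 6-(benzyloxy)-3,4-difluorophthalaldehyde
Product: 28 6-(benzyloxy)-4-{2,3-bis(benzyloxy)-5-[2,6-bis(benzyloxy)-4-formylphenoxy]phenoxy}-3-fluorophthalaldehyde (trimer A–C fluoride)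
Conditions: K2CO3, DMF, 4 Å MS, 0 °C to rt, Ar (6 in slight excess)
Reagents that add atoms: none
Why: Nucleophilic aromatic substitution at C1 of 6: this carbon is para to the C4 formyl group, meta to the benzyloxy donor and next to a ring hydrogen, whereas C2 is para to the donor and flanked on both sides, so the phenoxide should enter at C1 only; dry carbonate and low temperature protect the dialdehyde from disproportionation.

Step 15
Reactants: 28 trimer A–C fluoride; 22 2,6-bis(benzyloxy)benzene-1,4-diol
Product: 29 tetramer A–D phenol (fluorine on C2 of ring C replaced by a 3,5-bis(benzyloxy)-4-hydroxyphenoxy group)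
Conditions: Cs2CO3, DMSO, 4 Å MS, 60–70 °C, Ar (22 in threefold excess)
Reagents that add atoms: none
Why: Nucleophilic aromatic substitution at C2, activated by the ortho C3 formyl group; the hydroxyl of 22 that has no ortho substituent is the more acidic and the only one able to reach the flanked C2, because attack by the other hydroxyl would create a diaryl ether with four ortho substituents, and the excess of 22 suppresses double arylation.

Step 16
Reactants: 29 tetramer A–D phenol; 6 6-(benzyloxy)-3,4-difluorophthalaldehyde
Product: 30 pentamer A–E fluoride (ring D oxygen bonded to C1 of a 5-(benzyloxy)-2-fluoro-3,4-diformylphenyl ring E)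
Conditions: K2CO3, DMF, 4 Å MS, rt to 40 °C, Ar (6 in slight excess)
Reagents that add atoms: none
Why: Nucleophilic aromatic substitution as in step 14; the hindered phenoxide of ring D meets the most electrophilic and least hindered carbon of 6 (C1), which is what makes this flanked ether accessible without a metal.

Step 17
Reactants: 30 pentamer A–E fluoride; 22 2,6-bis(benzyloxy)benzene-1,4-diol
Product: 31 hexamer A–F phenol (fluorine on C2 of ring E replaced by a 3,5-bis(benzyloxy)-4-hydroxyphenoxy group)
Conditions: Cs2CO3, DMSO, 4 Å MS, 60–70 °C, Ar (22 in threefold excess)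
Reagents that add atoms: none
Why: Nucleophilic aromatic substitution at C2 of ring E with the same site selectivity on both partners as in step 15.

Step 18
Reactants: 31 hexamer A–F phenol; 6 6-(benzyloxy)-3,4-difluorophthalaldehyde
Product: 32 heptamer A–G fluoride (ring F oxygen bonded to C1 of a 5-(benzyloxy)-2-fluoro-3,4-diformylphenyl ring G)
Conditions: K2CO3, DMF, 4 Å MS, rt to 40 °C, Ar (6 in slight excess)
Reagents that add atoms: none
Why: Nucleophilic aromatic substitution at C1 of 6, as in steps 14 and 16.

Step 19
Reactants: 32 heptamer A–G fluoride; 25 3,4,5-tris(benzyloxy)phenol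
Product: 33 octamer hepta-aldehyde (formyl on C4 of ring A and on C3 and C4 of rings C, E and G; fourteen benzyl ethers)
Conditions: Cs2CO3, DMSO, 4 Å MS, 60–70 °C, Ar
Reagents that add atoms: none
Why: Nucleophilic aromatic substitution at C2 of ring G, activated by the ortho C3 formyl group; 25 has a single unhindered hydroxyl, so no selectivity issue arises.

Step 20
Reactants: 33 octamer hepta-aldehyde
Product: 35 tetradecabenzyl octamer heptaphenol, via octamer heptaformate 34 (not isolated)
Conditions: mCPBA (excess), CH2Cl2, 0 °C to rt; aq. Na2S2O3/NaHCO3 wash; Et3N, MeOH/THF, Ar, rt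
Reagents that add atoms: 3-chloroperbenzoic acid, OOC(=O)c1cccc(Cl)c1
Why: Baeyer–Villiger oxidation of aryl aldehydes (the peracid form of the Dakin reaction): the peracid adds to each formyl carbon to give a Criegee adduct, the aryl group migrates from carbon to peroxide oxygen with loss of 3-chlorobenzoate, and the aryl formates of 34 are cleaved by amine-catalysed methanolysis. The closest known reactions are the conversions of 3,4,5-trialkoxy- and 2-alkoxybenzaldehydes into phenols with the same peracid, rehearsed in steps 8 and 11, and twofold oxidations of dialkoxy aromatic dialdehydes. No ring closes and no stereocentre forms; seven aryl C–C bonds are exchanged for seven aryl C–O bonds. The selectivity needed is aryl over hydride migration at every site: the ring A formyl has a para aryloxy group, each C4 formyl an ortho benzyloxy and a para aryloxy group, and each C3 formyl an ortho aryloxy group, and once the neighbouring C4 formyl has become a formate the C3 formyl gains a second ortho oxygen. The C4 formyl groups should therefore react first and the C3 formyl groups last. Benzyl and diaryl ethers are inert to the peracid at this temperature; hydroxylation of the electron-rich rings B, D, F and H is the competing process and is limited by low temperature and by destroying the excess peracid before the formates are cleaved. Methanolysis is run with Et3N under argon because the new catechol units would be oxidised by air in stronger base.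

Step 21
Reactants: 35 tetradecabenzyl octamer heptaphenol
Product: 36 CNP0175816.0 (free octamer, 21 hydroxyls)
Conditions: H2 (1 atm), 10% Pd/C, THF/MeOH, rt; filtration and evaporation under Ar
Reagents that add atoms: none
Why: Hydrogenolysis of the fourteen aryl benzyl ethers over palladium on carbon; diaryl ethers are stable under these conditions and the only by-product is volatile, so the air-sensitive polyphenol is obtained by filtration and evaporation.

## Compound list

1 | 3,4-difluorophenol | Oc1ccc(F)c(F)c1 | starting material
2 | 4,5-difluoro-2-hydroxybenzaldehyde | O=Cc1cc(F)c(F)cc1O | intermediate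
3 | 2-(benzyloxy)-4,5-difluorobenzaldehyde | O=Cc1cc(F)c(F)cc1OCc1ccccc1 | intermediate
4 | lithium [2-(benzyloxy)-4,5-difluorophenyl]{[2-(dimethylamino)ethyl](methyl)amino}methanolate (racemic; formed in the flask, not isolated) | [Li+].[O-]C(N(C)CCN(C)C)c1cc(F)c(F)cc1OCc1ccccc1 | intermediate
5 | 6-lithio derivative of 4, lithium on the ring carbon between the carbinol carbon and fluorine (formed in the flask, not isolated) | [Li+].[O-]C(N(C)CCN(C)C)c1c([Li])c(F)c(F)cc1OCc1ccccc1 | intermediate
6 | 6-(benzyloxy)-3,4-difluorophthalaldehyde | O=Cc1c(C=O)c(F)c(F)cc1OCc1ccccc1 | intermediate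
7 | 3,5-bis(benzyloxy)benzaldehyde | O=Cc1cc(OCc2ccccc2)cc(OCc2ccccc2)c1 | starting material
8 | 2-[3,5-bis(benzyloxy)phenyl]-1,3-dioxolane | C1COC(O1)c1cc(OCc2ccccc2)cc(OCc2ccccc2)c1 | intermediate
9 | [2,6-bis(benzyloxy)-4-(1,3-dioxolan-2-yl)phenyl]lithium (formed in the flask, not isolated) | [Li]c1c(OCc2ccccc2)cc(cc1OCc1ccccc1)C1OCCO1 | intermediate
10 | 2-[3,5-bis(benzyloxy)-4-fluorophenyl]-1,3-dioxolane (formed in the flask, not isolated) | Fc1c(OCc2ccccc2)cc(cc1OCc1ccccc1)C1OCCO1 | intermediate
11 | 3,5-bis(benzyloxy)-4-fluorobenzaldehyde | O=Cc1cc(OCc2ccccc2)c(F)c(OCc2ccccc2)c1 | intermediate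
12 | 3,4,5-trihydroxybenzaldehyde | O=Cc1cc(O)c(O)c(O)c1 | starting material
13 | 3,4-bis(benzyloxy)-5-hydroxybenzaldehyde | O=Cc1cc(O)c(OCc2ccccc2)c(OCc2ccccc2)c1 | intermediate
14 | 3-(allyloxy)-4,5-bis(benzyloxy)benzaldehyde | O=Cc1cc(OCC=C)c(OCc2ccccc2)c(OCc2ccccc2)c1 | intermediate
15 | 3-(allyloxy)-4,5-bis(benzyloxy)phenyl formate (formed in the flask, not isolated) | O=COc1cc(OCC=C)c(OCc2ccccc2)c(OCc2ccccc2)c1 | intermediate
16 | 3-(allyloxy)-4,5-bis(benzyloxy)phenol | Oc1cc(OCC=C)c(OCc2ccccc2)c(OCc2ccccc2)c1 | intermediate
17 | 1,3-bis(benzyloxy)benzene | C(Oc1cccc(OCc2ccccc2)c1)c1ccccc1 | starting material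
18 | [2,6-bis(benzyloxy)phenyl]lithium (formed in the flask, not isolated) | [Li]c1c(OCc2ccccc2)cccc1OCc1ccccc1 | intermediate
19 | dimethyl [2,6-bis(benzyloxy)phenyl]boronate (formed in the flask, not isolated) | COB(OC)c1c(OCc2ccccc2)cccc1OCc1ccccc1 | intermediate
20 | 2,6-bis(benzyloxy)phenol | Oc1c(OCc2ccccc2)cccc1OCc1ccccc1 | intermediate
21 | 2,6-bis(benzyloxy)-1,4-benzoquinone (formed in the flask, not isolated) | O=C1C=C(OCc2ccccc2)C(=O)C(OCc2ccccc2)=C1 | intermediate
22 | 2,6-bis(benzyloxy)benzene-1,4-diol | Oc1cc(OCc2ccccc2)c(O)c(OCc2ccccc2)c1 | intermediate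
23 | 3,4,5-tris(benzyloxy)benzaldehyde | O=Cc1cc(OCc2ccccc2)c(OCc2ccccc2)c(OCc2ccccc2)c1 | starting material
24 | 3,4,5-tris(benzyloxy)phenyl formate (formed in the flask, not isolated) | O=COc1cc(OCc2ccccc2)c(OCc2ccccc2)c(OCc2ccccc2)c1 | intermediate
25 | 3,4,5-tris(benzyloxy)phenol | Oc1cc(OCc2ccccc2)c(OCc2ccccc2)c(OCc2ccccc2)c1 | intermediate
26 | dimer A–B allyl ether: 4-[3-(allyloxy)-4,5-bis(benzyloxy)phenoxy]-3,5-bis(benzyloxy)benzaldehyde | O=Cc1cc(OCc9ccccc9)c(Oc2cc(OCc9ccccc9)c(OCc9ccccc9)c(OCC=C)c2)c(OCc9ccccc9)c1 | intermediate
27 | dimer A–B phenol: 3,5-bis(benzyloxy)-4-[3,4-bis(benzyloxy)-5-hydroxyphenoxy]benzaldehyde | O=Cc1cc(OCc9ccccc9)c(Oc2cc(OCc9ccccc9)c(OCc9ccccc9)c(O)c2)c(OCc9ccccc9)c1 | intermediate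
28 | trimer A–C fluoride: 6-(benzyloxy)-4-{2,3-bis(benzyloxy)-5-[2,6-bis(benzyloxy)-4-formylphenoxy]phenoxy}-3-fluorophthalaldehyde | O=Cc1cc(OCc9ccccc9)c(Oc2cc(OCc9ccccc9)c(OCc9ccccc9)c(Oc3cc(OCc9ccccc9)c(C=O)c(C=O)c3F)c2)c(OCc9ccccc9)c1 | intermediate
29 | tetramer A–D phenol: 28 with the fluorine on C2 of ring C replaced by a 3,5-bis(benzyloxy)-4-hydroxyphenoxy group (ring D) | O=Cc1cc(OCc9ccccc9)c(Oc2cc(OCc9ccccc9)c(OCc9ccccc9)c(Oc3cc(OCc9ccccc9)c(C=O)c(C=O)c3Oc3cc(OCc9ccccc9)c(O)c(OCc9ccccc9)c3)c2)c(OCc9ccccc9)c1 | intermediate
30 | pentamer A–E fluoride: 29 with the ring D hydroxyl oxygen bonded to C1 of a 5-(benzyloxy)-2-fluoro-3,4-diformylphenyl group (ring E) | O=Cc1cc(OCc9ccccc9)c(Oc2cc(OCc9ccccc9)c(OCc9ccccc9)c(Oc3cc(OCc9ccccc9)c(C=O)c(C=O)c3Oc3cc(OCc9ccccc9)c(Oc4cc(OCc9ccccc9)c(C=O)c(C=O)c4F)c(OCc9ccccc9)c3)c2)c(OCc9ccccc9)c1 | intermediate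
31 | hexamer A–F phenol: 30 with the fluorine on C2 of ring E replaced by a 3,5-bis(benzyloxy)-4-hydroxyphenoxy group (ring F) | O=Cc1cc(OCc9ccccc9)c(Oc2cc(OCc9ccccc9)c(OCc9ccccc9)c(Oc3cc(OCc9ccccc9)c(C=O)c(C=O)c3Oc3cc(OCc9ccccc9)c(Oc4cc(OCc9ccccc9)c(C=O)c(C=O)c4Oc4cc(OCc9ccccc9)c(O)c(OCc9ccccc9)c4)c(OCc9ccccc9)c3)c2)c(OCc9ccccc9)c1 | intermediate
32 | heptamer A–G fluoride: 31 with the ring F hydroxyl oxygen bonded to C1 of a 5-(benzyloxy)-2-fluoro-3,4-diformylphenyl group (ring G) | O=Cc1cc(OCc9ccccc9)c(Oc2cc(OCc9ccccc9)c(OCc9ccccc9)c(Oc3cc(OCc9ccccc9)c(C=O)c(C=O)c3Oc3cc(OCc9ccccc9)c(Oc4cc(OCc9ccccc9)c(C=O)c(C=O)c4Oc4cc(OCc9ccccc9)c(Oc5cc(OCc9ccccc9)c(C=O)c(C=O)c5F)c(OCc9ccccc9)c4)c(OCc9ccccc9)c3)c2)c(OCc9ccccc9)c1 | intermediate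
33 | octamer hepta-aldehyde: 32 with the fluorine on C2 of ring G replaced by a 3,4,5-tris(benzyloxy)phenoxy group (ring H); formyl on C4 of ring A and on C3 and C4 of rings C, E and G | O=Cc1cc(OCc9ccccc9)c(Oc2cc(OCc9ccccc9)c(OCc9ccccc9)c(Oc3cc(OCc9ccccc9)c(C=O)c(C=O)c3Oc3cc(OCc9ccccc9)c(Oc4cc(OCc9ccccc9)c(C=O)c(C=O)c4Oc4cc(OCc9ccccc9)c(Oc5cc(OCc9ccccc9)c(C=O)c(C=O)c5Oc5cc(OCc9ccccc9)c(OCc9ccccc9)c(OCc9ccccc9)c5)c(OCc9ccccc9)c4)c(OCc9ccccc9)c3)c2)c(OCc9ccccc9)c1 | intermediate
34 | octamer heptaformate: 33 with each formyl group replaced by a formyloxy group (formed in the flask, not isolated) | O=COc1cc(OCc9ccccc9)c(Oc2cc(OCc9ccccc9)c(OCc9ccccc9)c(Oc3cc(OCc9ccccc9)c(OC=O)c(OC=O)c3Oc3cc(OCc9ccccc9)c(Oc4cc(OCc9ccccc9)c(OC=O)c(OC=O)c4Oc4cc(OCc9ccccc9)c(Oc5cc(OCc9ccccc9)c(OC=O)c(OC=O)c5Oc5cc(OCc9ccccc9)c(OCc9ccccc9)c(OCc9ccccc9)c5)c(OCc9ccccc9)c4)c(OCc9ccccc9)c3)c2)c(OCc9ccccc9)c1 | intermediate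
35 | octamer heptaphenol with fourteen benzyl ethers: free hydroxyl on C4 of ring A and on C3 and C4 of rings C, E and G | Oc1cc(OCc9ccccc9)c(Oc2cc(OCc9ccccc9)c(OCc9ccccc9)c(Oc3cc(OCc9ccccc9)c(O)c(O)c3Oc3cc(OCc9ccccc9)c(Oc4cc(OCc9ccccc9)c(O)c(O)c4Oc4cc(OCc9ccccc9)c(Oc5cc(OCc9ccccc9)c(O)c(O)c5Oc5cc(OCc9ccccc9)c(OCc9ccccc9)c(OCc9ccccc9)c5)c(OCc9ccccc9)c4)c(OCc9ccccc9)c3)c2)c(OCc9ccccc9)c1 | intermediate
36 | CNP0175816.0: octameric aryl ether A–H with 21 free hydroxyls | Oc1cc(O)c(Oc2cc(O)c(O)c(Oc3cc(O)c(O)c(O)c3Oc3cc(O)c(Oc4cc(O)c(O)c(O)c4Oc4cc(O)c(Oc5cc(O)c(O)c(O)c5Oc5cc(O)c(O)c(O)c5)c(O)c4)c(O)c3)c2)c(O)c1 | target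

## Step count and least certain steps

Total step count: 21. Longest linear sequence: 13 steps (steps 6 to 8, then 12 to 21, starting from 12).

Step 20, the key step. What may go wrong: hydride instead of aryl migration at the least electron-rich formyl groups (C3 of rings C, E and G, which have one ortho aryloxy donor and a formyl neighbour), which would lead to carboxylic acids; incomplete conversion of seven sites; peracid hydroxylation of the tetraoxygenated rings; and air oxidation of the new catechol units during formate cleavage. Fallback, setting out from 33 and coming back to the route at 35: the oxidation is divided into two mechanistically different stages. A limited amount of mCPBA at −20 to 0 °C followed by Et3N/MeOH should convert only the four best-activated formyl groups (ring A and C4 of rings C, E and G) and give the octamer tetraphenol trialdehyde F1. In F1 every remaining formyl group is ortho to a free hydroxyl, which is the substrate class of the classical alkaline Dakin reaction, so H2O2 with NaOH in degassed THF/water at 0 °C should drive aryl migration from the phenoxide of F1 and give 35.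

Step 3. What may go wrong: deprotonation at the carbon between the benzyloxy group and fluorine instead of the carbon next to the amino alkoxide, loss of LiF to an aryne if the temperature rises, and amine attack on the activated fluoride during work-up. Fallback, setting out from 2 and coming back to the route at 6: the competing site is shielded sterically. Silylation of 2 with i-Pr3SiCl and imidazole gives 4,5-difluoro-2-[(triisopropylsilyl)oxy]benzaldehyde F2. Acetalisation of F2 with ethylene glycol gives 2-{4,5-difluoro-2-[(triisopropylsilyl)oxy]phenyl}-1,3-dioxolane F3. Lithiation of F3 with s-BuLi at −78 °C, now possible only between the acetal carbon and fluorine because the bulky silyl ether blocks its own ortho position, and quenching with DMF give 2-(1,3-dioxolan-2-yl)-5,6-difluoro-3-[(triisopropylsilyl)oxy]benzaldehyde F4. Dilute HCl in THF converts F4 into 3,4-difluoro-6-[(triisopropylsilyl)oxy]phthalaldehyde F5. CsF with BnBr in DMF at 0 °C exchanges the silyl group of F5 for a benzyl group and gives 6.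

Step 12. What may go wrong: slow addition of the phenoxide to a carbon that is flanked by two benzyloxy groups and activated by one formyl group only, so that the prolonged heating leads to disproportionation of the aldehyde or isomerisation of the allyl ether. Fallback, setting out from 16 and coming back to the route at 26: the ether is made by copper catalysis instead. Commercial 4-bromo-3,5-dihydroxybenzoic acid is perbenzylated (BnBr, K2CO3, DMF) to benzyl 3,5-bis(benzyloxy)-4-bromobenzoate F6. Reduction of F6 with i-Bu2AlH gives [3,5-bis(benzyloxy)-4-bromophenyl]methanol F7. Oxidation of F7 with MnO2 gives 3,5-bis(benzyloxy)-4-bromobenzaldehyde F8. Ullmann coupling of F8 with 16 (CuI, picolinic acid, K3PO4, DMSO, 90 °C) gives 26.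

Step 15. What may go wrong: arylation at the flanked hydroxyl of 22 or at both hydroxyls, oxidation of the hydroquinone to the quinone by traces of air, and base-induced disproportionation of the dialdehyde unit during heating. Fallback, setting out from 12 and 28 and coming back to the route at 29: the flanked hydroxyl is protected. Allylation of 12 at its most acidic hydroxyl (allyl bromide, one equivalent, NaHCO3, DMF) gives 4-(allyloxy)-3,5-dihydroxybenzaldehyde F9. Benzylation of F9 (BnBr, K2CO3, DMF) gives 4-(allyloxy)-3,5-bis(benzyloxy)benzaldehyde F10. Baeyer–Villiger oxidation of F10 and methanolysis as in step 8 give 4-(allyloxy)-3,5-bis(benzyloxy)phenol F11. Displacement of the fluoride of 28 by F11 under the conditions of step 15 gives the tetramer A–D ring D allyl ether F12. Deallylation of F12 with Pd(PPh3)4 and sodium 4-methylbenzenesulfinate in THF/MeOH gives 29.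

Step 17. What may go wrong: the same loss of site selectivity and hydroquinone oxidation as in step 15, now on a substrate with two dialdehyde units. Fallback, setting out from 30 and coming back to the route at 31: 30 is treated with 4-(allyloxy)-3,5-bis(benzyloxy)phenol F11 under the conditions of step 17 to give the hexamer A–F ring F allyl ether F13, and deallylation of F13 with Pd(PPh3)4 and sodium 4-methylbenzenesulfinate gives 31.

## Further compounds

F1 | step 20 | octamer tetraphenol trialdehyde: 35 in which the C3 positions of rings C, E and G still carry formyl groups | Oc1cc(OCc9ccccc9)c(Oc2cc(OCc9ccccc9)c(OCc9ccccc9)c(Oc3cc(OCc9ccccc9)c(O)c(C=O)c3Oc3cc(OCc9ccccc9)c(Oc4cc(OCc9ccccc9)c(O)c(C=O)c4Oc4cc(OCc9ccccc9)c(Oc5cc(OCc9ccccc9)c(O)c(C=O)c5Oc5cc(OCc9ccccc9)c(OCc9ccccc9)c(OCc9ccccc9)c5)c(OCc9ccccc9)c4)c(OCc9ccccc9)c3)c2)c(OCc9ccccc9)c1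
F2 | step 3 | 4,5-difluoro-2-[(triisopropylsilyl)oxy]benzaldehyde | O=Cc1cc(F)c(F)cc1O[Si](C(C)C)(C(C)C)C(C)C
F3 | step 3 | 2-{4,5-difluoro-2-[(triisopropylsilyl)oxy]phenyl}-1,3-dioxolane | Fc1cc(O[Si](C(C)C)(C(C)C)C(C)C)c(cc1F)C1OCCO1
F4 | step 3 | 2-(1,3-dioxolan-2-yl)-5,6-difluoro-3-[(triisopropylsilyl)oxy]benzaldehyde | O=Cc1c(F)c(F)cc(O[Si](C(C)C)(C(C)C)C(C)C)c1C1OCCO1
F5 | step 3 | 3,4-difluoro-6-[(triisopropylsilyl)oxy]phthalaldehyde | O=Cc1c(C=O)c(F)c(F)cc1O[Si](C(C)C)(C(C)C)C(C)C
F6 | step 12 | benzyl 3,5-bis(benzyloxy)-4-bromobenzoate | O=C(OCc1ccccc1)c1cc(OCc2ccccc2)c(Br)c(OCc2ccccc2)c1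
F7 | step 12 | [3,5-bis(benzyloxy)-4-bromophenyl]methanol | OCc1cc(OCc2ccccc2)c(Br)c(OCc2ccccc2)c1
F8 | step 12 | 3,5-bis(benzyloxy)-4-bromobenzaldehyde | O=Cc1cc(OCc2ccccc2)c(Br)c(OCc2ccccc2)c1
F9 | step 15 | 4-(allyloxy)-3,5-dihydroxybenzaldehyde | O=Cc1cc(O)c(OCC=C)c(O)c1
F10 | step 15 | 4-(allyloxy)-3,5-bis(benzyloxy)benzaldehyde | O=Cc1cc(OCc2ccccc2)c(OCC=C)c(OCc2ccccc2)c1
F11 | step 15 | 4-(allyloxy)-3,5-bis(benzyloxy)phenol | Oc1cc(OCc2ccccc2)c(OCC=C)c(OCc2ccccc2)c1
F12 | step 15 | tetramer A–D ring D allyl ether (29 with its ring D hydroxyl allylated) | O=Cc1cc(OCc9ccccc9)c(Oc2cc(OCc9ccccc9)c(OCc9ccccc9)c(Oc3cc(OCc9ccccc9)c(C=O)c(C=O)c3Oc3cc(OCc9ccccc9)c(OCC=C)c(OCc9ccccc9)c3)c2)c(OCc9ccccc9)c1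
F13 | step 17 | hexamer A–F ring F allyl ether (31 with its ring F hydroxyl allylated) | O=Cc1cc(OCc9ccccc9)c(Oc2cc(OCc9ccccc9)c(OCc9ccccc9)c(Oc3cc(OCc9ccccc9)c(C=O)c(C=O)c3Oc3cc(OCc9ccccc9)c(Oc4cc(OCc9ccccc9)c(C=O)c(C=O)c4Oc4cc(OCc9ccccc9)c(OCC=C)c(OCc9ccccc9)c4)c(OCc9ccccc9)c3)c2)c(OCc9ccccc9)c1
A1 | alternative 1 | racemic 2,3-bis(benzyloxy)-4-[(tert-butyldimethylsilyl)oxy]-4-[(E)-2-{2,3-bis(benzyloxy)-5-[2,4,6-tris(benzyloxy)phenoxy]phenoxy}ethenyl]cyclobut-2-en-1-one | O=C1C(OCc9ccccc9)=C(OCc9ccccc9)C1(O[Si](C)(C)C(C)(C)C)/C=C/Oc2cc(Oc3c(OCc9ccccc9)cc(OCc9ccccc9)cc3OCc9ccccc9)cc(OCc9ccccc9)c2OCc9ccccc9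
A2 | alternative 1 | trimer A–C with ring C free at C2–OH, silylated at C5 and benzylated at C3 and C4 | Oc1c(OCc9ccccc9)c(OCc9ccccc9)c(O[Si](C)(C)C(C)(C)C)cc1Oc2cc(Oc3c(OCc9ccccc9)cc(OCc9ccccc9)cc3OCc9ccccc9)cc(OCc9ccccc9)c2OCc9ccccc9
A3 | alternative 2 | dimethyl 4-(aryloxy)-3,5-dioxoheptanedioate, aryl being the perbenzylated heptamer B–H | COC(=O)CC(=O)C(Oc2cc(OCc9ccccc9)c(OCc9ccccc9)c(Oc3cc(OCc9ccccc9)c(OCc9ccccc9)c(OCc9ccccc9)c3Oc3cc(OCc9ccccc9)c(Oc4cc(OCc9ccccc9)c(OCc9ccccc9)c(OCc9ccccc9)c4Oc4cc(OCc9ccccc9)c(Oc5cc(OCc9ccccc9)c(OCc9ccccc9)c(OCc9ccccc9)c5Oc5cc(OCc9ccccc9)c(OCc9ccccc9)c(OCc9ccccc9)c5)c(OCc9ccccc9)c4)c(OCc9ccccc9)c3)c2)C(=O)CC(=O)OC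
A4 | alternative 2 | octamer with ring A as methyl 2,4,6-trihydroxybenzoate bearing the ether at C3 of the benzoate | COC(=O)c1c(O)cc(O)c(Oc2cc(OCc9ccccc9)c(OCc9ccccc9)c(Oc3cc(OCc9ccccc9)c(OCc9ccccc9)c(OCc9ccccc9)c3Oc3cc(OCc9ccccc9)c(Oc4cc(OCc9ccccc9)c(OCc9ccccc9)c(OCc9ccccc9)c4Oc4cc(OCc9ccccc9)c(Oc5cc(OCc9ccccc9)c(OCc9ccccc9)c(OCc9ccccc9)c5Oc5cc(OCc9ccccc9)c(OCc9ccccc9)c(OCc9ccccc9)c5)c(OCc9ccccc9)c4)c(OCc9ccccc9)c3)c2)c1O
A5 | alternative 3 | racemic 2-(aryloxy)-3,4-bis(benzyloxy)cyclobut-2-en-1-one, aryl being the perbenzylated trimer F–H | O=C1C(Oc4cc(OCc9ccccc9)c(Oc5cc(OCc9ccccc9)c(OCc9ccccc9)c(OCc9ccccc9)c5Oc5cc(OCc9ccccc9)c(OCc9ccccc9)c(OCc9ccccc9)c5)c(OCc9ccccc9)c4)=C(OCc9ccccc9)C1OCc9ccccc9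
A6 | alternative 3 | ethynyl ether of the perbenzylated tetramer A–D (ethynyloxy on C4 of ring D) | c9ccccc9COc1cc(OCc9ccccc9)c(Oc2cc(OCc9ccccc9)c(OCc9ccccc9)c(Oc3cc(OCc9ccccc9)c(OCc9ccccc9)c(OCc9ccccc9)c3Oc3cc(OCc9ccccc9)c(OC#C)c(OCc9ccccc9)c3)c2)c(OCc9ccccc9)c1
A7 | alternative 3 | octamer with free C5–OH on ring E, all other hydroxyls benzylated | c9ccccc9COc1cc(OCc9ccccc9)c(Oc2cc(OCc9ccccc9)c(OCc9ccccc9)c(Oc3cc(OCc9ccccc9)c(OCc9ccccc9)c(OCc9ccccc9)c3Oc3cc(OCc9ccccc9)c(Oc4cc(O)c(OCc9ccccc9)c(OCc9ccccc9)c4Oc4cc(OCc9ccccc9)c(Oc5cc(OCc9ccccc9)c(OCc9ccccc9)c(OCc9ccccc9)c5Oc5cc(OCc9ccccc9)c(OCc9ccccc9)c(OCc9ccccc9)c5)c(OCc9ccccc9)c4)c(OCc9ccccc9)c3)c2)c(OCc9ccccc9)c1
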